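**Overview**
- Cuts: the acid is traced back to a silyl-protected E-allylic alcohol. Three ring bonds, C8a–C4a, C5–C6 and C6–C7, are then cut together, which opens the benzene and pyran rings at once to an isopropenyl(alkoxy)carbene chromium complex with a pendant terminal alkyne. Further cuts are O1–C8a (alcohol onto an activated acyl chromate), C8–C8a (isopropenyllithium onto Cr(CO)6) and C4–C4a (acetylide onto a tosylate).
- Enabling feature: the ring C4a–C5–C6–C7–C8–C8a carries para oxygens, O1 on C8a as an ether and a free OH on C6. This is the hydroquinone monoether signature of a carbene/alkyne/CO benzannulation, and the pyran atoms O1–C2–C3–C4 already link the carbene oxygen to the alkyne carbon that becomes C4a.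
- Carbon sources: C4, C3, C2, its methyl and the whole side chain are the unbroken skeleton of (2E,6E)-farnesol. Acetylide brings C4a and C5, isopropenyl brings C8, its methyl and C7, and Cr(CO)6 brings C8a and C6.
- Forward order: oxidise and protect the chain terminus, install the tertiary carbinol, add the alkyne, hang the carbene on the carbinol oxygen, close the pyran and benzene rings in one operation, and finish the acid last.
- Stereochemistry: C2 (R) stems from a Sharpless epoxidation with D-(−)-diethyl tartrate and hydride opening at the neighbouring carbon, and its C–O bond is kept to the end. The two inner E-alkenes are those of farnesol, and the E-enoic acid geometry comes from the E-selective SeO2 oxidation.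

Key step: step 13

Remark: ring atoms carry chroman numbers (O1, C2–C4, C4a, C5–C8, C8a) and open-chain intermediates carry farnesol numbers. In the SMILES strings a terminal CO ligand is drawn Cr=C=O, and an η6-bound Cr(CO)3 unit is joined to its arene by a dot.

**Step 1**
Reactants: 1 (2E,6E)-farnesol
Product: 2 (2E,6E)-farnesyl acetate
Conditions: Ac2O, Et3N, DMAP (cat.), CH2Cl2, 0 °C to rt
Reagents that add atoms: acetic anhydride, CC(=O)OC(C)=O
Why: DMAP-catalysed O-acetylation is routine for a primary allylic alcohol, and the ester also deactivates the 2,3-alkene toward the allylic oxidation that follows.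

**Step 2**
Reactants: 2 (2E,6E)-farnesyl acetate
Product: 3 (2E,6E,10E)-12-hydroxyfarnesyl acetate
Conditions: SeO2 (cat.), t-BuOOH, salicylic acid (cat.), CH2Cl2, 0 °C to rt, stopped before full conversion
Reagents that add atoms: tert-butyl hydroperoxide, CC(C)(C)OO
Why: The SeO2-catalysed allylic (Riley) oxidation runs through an ene reaction and a [2,3]-sigmatropic shift that pick the most electron-rich terminal alkene and its E-methyl group, a selectivity well documented for farnesyl and geranyl esters, so the new allylic alcohol should be E.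

**Step 3**
Reactants: 3 (2E,6E,10E)-12-hydroxyfarnesyl acetate
Product: 4 (2E,6E,10E)-12-(triisopropylsilyloxy)farnesyl acetate
Conditions: i-Pr3SiCl, imidazole, DMF, rt
Reagents that add atoms: chlorotriisopropylsilane, CC(C)[Si](Cl)(C(C)C)C(C)C
Why: Imidazole-promoted silylation of a primary alcohol is standard, and the bulky silyl group is chosen because it must outlast hydride, acetylide and the acidic release of a triethylsilyl ether.

**Step 4**
Reactants: 4 (2E,6E,10E)-12-(triisopropylsilyloxy)farnesyl acetate
Product: 5 (2E,6E,10E)-12-(triisopropylsilyloxy)farnesol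
Conditions: K2CO3 (cat.), MeOH, 0 °C to rt
Reagents that add atoms: none
Why: Base-catalysed transesterification removes a primary acetate under conditions that leave a triisopropylsilyl ether and the alkenes alone.

**Step 5**
Reactants: 5 (2E,6E,10E)-12-(triisopropylsilyloxy)farnesol
Product: 6 (2R,3R,6E,10E)-2,3-epoxy-12-(triisopropylsilyloxy)farnesol
Conditions: Ti(OiPr)4 (cat.), D-(−)-diethyl tartrate (cat.), t-BuOOH, 4 Å molecular sieves, CH2Cl2, −20 °C
Reagents that add atoms: tert-butyl hydroperoxide, CC(C)(C)OO
Why: The Sharpless asymmetric epoxidation is steered by the free allylic hydroxyl, so only the 2,3-alkene reacts, and for an E-allylic alcohol of the geraniol type the D-(−)-tartrate catalyst gives the (2R,3R)-epoxide, whose C3 is the future C2.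

**Step 6**
Reactants: 6 (2R,3R,6E,10E)-2,3-epoxy-12-(triisopropylsilyloxy)farnesol
Product: 7 (3R,6E,10E)-3,7,11-trimethyl-12-(triisopropylsilyloxy)dodeca-6,10-diene-1,3-diol
Conditions: NaAlH2(OCH2CH2OCH3)2, THF, 0 °C to rt; aqueous work-up
Reagents that add atoms: none
Why: In this hydroxyl-directed reductive epoxide opening the aluminate bound at O1 delivers hydride to the secondary carbon C2, the known 1,3-diol-selective mode of 2,3-epoxy alcohols, so the C3–O bond and its R configuration stay untouched.

**Step 7**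
Reactants: 7 (3R,6E,10E)-3,7,11-trimethyl-12-(triisopropylsilyloxy)dodeca-6,10-diene-1,3-diol
Product: 8 (3R,6E,10E)-3-hydroxy-3,7,11-trimethyl-12-(triisopropylsilyloxy)dodeca-6,10-dien-1-yl 4-methylbenzenesulfonate
Conditions: TsCl, Et3N, DMAP (cat.), CH2Cl2, 0 °C
Reagents that add atoms: 4-toluenesulfonyl chloride, Cc1ccc(cc1)S(=O)(=O)Cl
Why: Chemoselective sulfonylation works because the primary hydroxyl is tosylated far faster than the hindered tertiary one.

**Step 8**
Reactants: 8 (3R,6E,10E)-3-hydroxy-3,7,11-trimethyl-12-(triisopropylsilyloxy)dodeca-6,10-dien-1-yl 4-methylbenzenesulfonate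
Product: 9 (3R,6E,10E)-3,7,11-trimethyl-3-(triethylsilyloxy)-12-(triisopropylsilyloxy)dodeca-6,10-dien-1-yl 4-methylbenzenesulfonate
Conditions: Et3SiOTf, 2,6-lutidine, CH2Cl2, −78 to 0 °C
Reagents that add atoms: triethylsilyl trifluoromethanesulfonate, CC[Si](CC)(CC)OS(=O)(=O)C(F)(F)F
Why: Silyl triflate with lutidine is the standard silylation of a tertiary alcohol, and the cap keeps the oxygen from closing onto the tosylate under the basic conditions of the next step.

**Step 9**
Reactants: 9 (3R,6E,10E)-3,7,11-trimethyl-3-(triethylsilyloxy)-12-(triisopropylsilyloxy)dodeca-6,10-dien-1-yl 4-methylbenzenesulfonate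
Product: 10 (5R,8E,12E)-5,9,13-trimethyl-5-(triethylsilyloxy)-14-(triisopropylsilyloxy)tetradeca-8,12-dien-1-yne
Conditions: LiC≡CH·H2NCH2CH2NH2, DMSO, rt
Reagents that add atoms: lithium acetylide ethylenediamine complex, [Li+].[C-]#C.NCCN
Why: SN2 alkylation of lithium acetylide by a primary sulfonate in a dipolar aprotic solvent is a standard terminal alkyne synthesis and adds the two carbons that become C4a and C5.

**Step 10**
Reactants: 10 (5R,8E,12E)-5,9,13-trimethyl-5-(triethylsilyloxy)-14-(triisopropylsilyloxy)tetradeca-8,12-dien-1-yne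
Product: 11 (5R,8E,12E)-5,9,13-trimethyl-14-(triisopropylsilyloxy)tetradeca-8,12-dien-1-yn-5-ol
Conditions: camphorsulfonic acid (cat.), MeOH–CH2Cl2, 0 °C
Reagents that add atoms: none
Why: Acid-catalysed methanolysis sorts silyl ethers by the bulk at silicon, so the triethylsilyl group should leave while the triisopropylsilyl ether stays.

**Step 11**
Reactants: 12 2-bromopropene; 13 chromium hexacarbonyl Cr(CO)6
Product: 16 tetramethylammonium pentacarbonyl(methacryloyl)chromate, via isopropenyllithium 14 (not isolated), via lithium pentacarbonyl(methacryloyl)chromate 15 (not isolated)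
Conditions: 12, t-BuLi (2 equiv), Et2O, −78 °C; 13, Et2O, 0 °C to rt; then Me4NBr, degassed H2O, extraction into CH2Cl2
Reagents that add atoms: tetramethylammonium bromide, C[N+](C)(C)C.[Br-]
Why: This is the Fischer acylmetalate synthesis, in which bromine–lithium exchange gives 14, 14 adds to a CO ligand of 13, and salt metathesis gives the storable ammonium salt.

**Step 12**
Reactants: 16 tetramethylammonium pentacarbonyl(methacryloyl)chromate; 11 (5R,8E,12E)-5,9,13-trimethyl-14-(triisopropylsilyloxy)tetradeca-8,12-dien-1-yn-5-ol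
Product: 18 pentacarbonyl[isopropenyl(tert-alkoxy)carbene]chromium bearing the (5R)-oxy residue of 11, via acetoxy(isopropenyl)carbene complex 17 (not isolated)
Conditions: 16 (2 equiv), AcBr (2 equiv), CH2Cl2, −40 °C; then 11, concentrated solution, −40 to −10 °C; cold aq NaHCO3 wash, cold short silica plug under argon, used at once
Reagents that add atoms: none
Why: Proposed new method: O-acylation of 16 gives the acetoxycarbene 17, whose carbene carbon is electrophilic enough to take up a neutral alcohol by addition–elimination with loss of acetic acid; the closest known reaction type is this alcoholysis of acyloxycarbene complexes, established for primary and secondary alcohols including hindered terpenoid and carbohydrate ones but not for a tertiary carbinol such as 11, so 17 is used in excess and concentrated, and the C2–O bond is not involved.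

**Step 13**
Reactants: 18 pentacarbonyl[isopropenyl(tert-alkoxy)carbene]chromium bearing the (5R)-oxy residue of 11
Product: 21 (R)-6-acetoxy-2,8-dimethyl-2-[(3E,7E)-4,8-dimethyl-9-(triisopropylsilyloxy)nona-3,7-dienyl]chroman, via Cr(CO)3-bound chroman-6-ol 19 (not isolated), via Cr(CO)3-bound chroman-6-yl acetate 20 (not isolated)
Conditions: Ac2O, Et3N, THF (0.01 M), 50 °C, argon; then Et2O, air, daylight, rt
Reagents that add atoms: acetic anhydride, CC(=O)OC(C)=O
Why: Thermal loss of one cis CO ligand lets the tethered terminal alkyne bind and insert into the Cr=C bond with its internal carbon (C4a) bonding to the carbene carbon (C8a), after which CO insertion gives a chromium-bound dienylketene (new C5–C6 bond) whose 6π electrocyclisation onto the isopropenyl CH2 (new C6–C7 bond) and enolisation deliver the 4-alkoxyphenol complex 19. The closest known reaction type is the intramolecular Dötz benzannulation of alkoxycarbene pentacarbonylchromium complexes that carry the alkyne on the carbene oxygen. The pyran ring closes in a 6-exo-dig sense at the alkyne insertion (C8a–C4a), and the benzene ring closes by the six-electron electrocyclic closure of the dienylketene (C6–C7), a formal [3+2+1] assembly. No new stereocentre arises, and C2 is preserved because all four of its bonds, C2–O1 included, are spectators. The step needs the regiochemistry opposite to that of a free terminal alkyne (substituted carbon next to C8a, CH next to C6), which the three-carbon tether C2–C3–C4 enforces with help from the geminal substitution at C2, and it needs the alkyne to beat the trisubstituted chain alkenes, which are poor partners for an alkoxycarbene. Ac2O with Et3N caps the oxidation-prone hydroquinone monoether as 20, and air with light then strips the Cr(CO)3 unit.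

**Step 14**
Reactants: 21 (R)-6-acetoxy-2,8-dimethyl-2-[(3E,7E)-4,8-dimethyl-9-(triisopropylsilyloxy)nona-3,7-dienyl]chroman
Product: 22 (R)-6-acetoxy-2-[(3E,7E)-9-hydroxy-4,8-dimethylnona-3,7-dienyl]-2,8-dimethylchroman
Conditions: HF·pyridine, pyridine, THF, 0 °C to rt
Reagents that add atoms: none
Why: Fluoride-mediated desilylation in a weakly acidic buffered medium frees the primary allylic alcohol without the basic fluoride or alkoxide that would cleave the aryl acetate.

**Step 15**
Reactants: 22 (R)-6-acetoxy-2-[(3E,7E)-9-hydroxy-4,8-dimethylnona-3,7-dienyl]-2,8-dimethylchroman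
Product: 23 (2E,6E)-9-[(R)-6-acetoxy-2,8-dimethylchroman-2-yl]-2,6-dimethylnona-2,6-dienal
Conditions: MnO2 (activated, excess), CH2Cl2, rt
Reagents that add atoms: none
Why: MnO2 oxidises allylic alcohols selectively to enals without E/Z isomerisation, and the acetate keeps the electron-rich aromatic ring out of reach of the oxidant.

**Step 16**
Reactants: 23 (2E,6E)-9-[(R)-6-acetoxy-2,8-dimethylchroman-2-yl]-2,6-dimethylnona-2,6-dienal
Product: 24 (2E,6E)-9-[(R)-6-acetoxy-2,8-dimethylchroman-2-yl]-2,6-dimethylnona-2,6-dienoic acid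
Conditions: NaClO2, NaH2PO4, 2-methyl-2-butene, t-BuOH–H2O, rt
Reagents that add atoms: sodium chlorite, [Na+].[O-]Cl=O
Why: The Pinnick oxidation converts enals to enoic acids with retention of alkene geometry, and the scavenger alkene shields the chain alkenes and the arene from hypochlorous acid.

**Step 17**
Reactants: 24 (2E,6E)-9-[(R)-6-acetoxy-2,8-dimethylchroman-2-yl]-2,6-dimethylnona-2,6-dienoic acid
Product: 25 (2E,6E)-9-[(2R)-6-hydroxy-2,8-dimethylchroman-2-yl]-2,6-dimethylnona-2,6-dienoic acid (CNP0176653.1)
Conditions: K2CO3, degassed MeOH, argon, 0 °C to rt; then 1 M HCl to pH 3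
Reagents that add atoms: none
Why: Base-mediated methanolysis of an aryl acetate is fast and mild, the carboxylate is inert to it, exclusion of air protects the phenoxide, and neither C2 nor the alkenes are affected.

**Compound list**
1 | (2E,6E)-farnesol | CC(C)=CCC/C(C)=C/CC/C(C)=C/CO | starting material
2 | (2E,6E)-farnesyl acetate | CC(C)=CCC/C(C)=C/CC/C(C)=C/COC(C)=O | intermediate
3 | (2E,6E,10E)-12-hydroxyfarnesyl acetate | C/C(=C\CC/C(C)=C/CC/C(C)=C/COC(C)=O)CO | intermediate
4 | (2E,6E,10E)-12-(triisopropylsilyloxy)farnesyl acetate | C/C(=C\CC/C(C)=C/CC/C(C)=C/COC(C)=O)CO[Si](C(C)C)(C(C)C)C(C)C | intermediate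
5 | (2E,6E,10E)-12-(triisopropylsilyloxy)farnesol | C/C(=C\CC/C(C)=C/CC/C(C)=C/CO)CO[Si](C(C)C)(C(C)C)C(C)C | intermediate
6 | (2R,3R,6E,10E)-2,3-epoxy-12-(triisopropylsilyloxy)farnesol | C/C(=C\CC/C(C)=C/CC[C@@]1(C)O[C@@H]1CO)CO[Si](C(C)C)(C(C)C)C(C)C | intermediate
7 | (3R,6E,10E)-3,7,11-trimethyl-12-(triisopropylsilyloxy)dodeca-6,10-diene-1,3-diol | C/C(=C\CC/C(C)=C/CC[C@@](C)(O)CCO)CO[Si](C(C)C)(C(C)C)C(C)C | intermediate
8 | primary tosylate of 7, tertiary OH free, (3R) | C/C(=C\CC/C(C)=C/CC[C@@](C)(O)CCOS(=O)(=O)c1ccc(C)cc1)CO[Si](C(C)C)(C(C)C)C(C)C | intermediate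
9 | 3-O-triethylsilyl ether of 8, (3R) | C/C(=C\CC/C(C)=C/CC[C@@](C)(O[Si](CC)(CC)CC)CCOS(=O)(=O)c1ccc(C)cc1)CO[Si](C(C)C)(C(C)C)C(C)C | intermediate
10 | (5R,8E,12E)-5,9,13-trimethyl-5-(triethylsilyloxy)-14-(triisopropylsilyloxy)tetradeca-8,12-dien-1-yne | C/C(=C\CC/C(C)=C/CC[C@@](C)(O[Si](CC)(CC)CC)CCC#C)CO[Si](C(C)C)(C(C)C)C(C)C | intermediate
11 | (5R,8E,12E)-5,9,13-trimethyl-14-(triisopropylsilyloxy)tetradeca-8,12-dien-1-yn-5-ol | C/C(=C\CC/C(C)=C/CC[C@@](C)(O)CCC#C)CO[Si](C(C)C)(C(C)C)C(C)C | intermediate
12 | 2-bromopropene | C=C(C)Br | starting material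
13 | chromium hexacarbonyl Cr(CO)6 | O=C=[Cr](=C=O)(=C=O)(=C=O)(=C=O)=C=O | starting material
14 | isopropenyllithium | [Li]C(C)=C | intermediate
15 | lithium pentacarbonyl(methacryloyl)chromate | C=C(C)C([O-])=[Cr](=C=O)(=C=O)(=C=O)(=C=O)=C=O.[Li+] | intermediate
16 | tetramethylammonium pentacarbonyl(methacryloyl)chromate | C=C(C)C([O-])=[Cr](=C=O)(=C=O)(=C=O)(=C=O)=C=O.C[N+](C)(C)C | intermediate
17 | pentacarbonyl[acetoxy(isopropenyl)carbene]chromium | C=C(C)C(OC(C)=O)=[Cr](=C=O)(=C=O)(=C=O)(=C=O)=C=O | intermediate
18 | pentacarbonyl[isopropenyl(tert-alkoxy)carbene]chromium, alkoxy = (5R)-oxy residue of 11 | C/C(=C\CC/C(C)=C/CC[C@@](C)(OC(C(C)=C)=[Cr](=C=O)(=C=O)(=C=O)(=C=O)=C=O)CCC#C)CO[Si](C(C)C)(C(C)C)C(C)C | intermediate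
19 | tricarbonylchromium complex (either arene face) of the (R)-chroman-6-ol with the silylated side chain | C/C(=C\CC[C@]1(C)CCc2cc(O)cc(C)c2O1)CC/C=C(\C)CO[Si](C(C)C)(C(C)C)C(C)C.O=C=[Cr](=C=O)=C=O | intermediate
20 | tricarbonylchromium complex (either arene face) of 21 | C/C(=C\CC[C@]1(C)CCc2cc(OC(C)=O)cc(C)c2O1)CC/C=C(\C)CO[Si](C(C)C)(C(C)C)C(C)C.O=C=[Cr](=C=O)=C=O | intermediate
21 | (R)-6-acetoxy-2,8-dimethyl-2-[(3E,7E)-4,8-dimethyl-9-(triisopropylsilyloxy)nona-3,7-dienyl]chroman | C/C(=C\CC[C@]1(C)CCc2cc(OC(C)=O)cc(C)c2O1)CC/C=C(\C)CO[Si](C(C)C)(C(C)C)C(C)C | intermediate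
22 | (R)-6-acetoxy-2-[(3E,7E)-9-hydroxy-4,8-dimethylnona-3,7-dienyl]-2,8-dimethylchroman | C/C(=C\CC[C@]1(C)CCc2cc(OC(C)=O)cc(C)c2O1)CC/C=C(\C)CO | intermediate
23 | (2E,6E)-9-[(R)-6-acetoxy-2,8-dimethylchroman-2-yl]-2,6-dimethylnona-2,6-dienal | C/C(=C\CC[C@]1(C)CCc2cc(OC(C)=O)cc(C)c2O1)CC/C=C(\C)C=O | intermediate
24 | (2E,6E)-9-[(R)-6-acetoxy-2,8-dimethylchroman-2-yl]-2,6-dimethylnona-2,6-dienoic acid | C/C(=C\CC[C@]1(C)CCc2cc(OC(C)=O)cc(C)c2O1)CC/C=C(\C)C(=O)O | intermediate
25 | (2E,6E)-9-[(2R)-6-hydroxy-2,8-dimethylchroman-2-yl]-2,6-dimethylnona-2,6-dienoic acid, CNP0176653.1 | C/C(=C\CC[C@]1(C)CCc2cc(O)cc(C)c2O1)CC/C=C(\C)C(=O)O | target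

**Step count**
Total step count: 17. Longest linear sequence: 16 (steps 1–10 and 12–17 from farnesol). Step 11 is a one-step side branch.

**Steps most likely to fail**

Step 12. Addition of the hindered neutral carbinol may be slower than the thermal decay of the acetoxycarbene. Acetyl transfer to the alcohol may compete, and the tertiary alkoxy group may be lost again by ionisation or elimination.
- The fallback uses only established cross-coupling chemistry and no carbene. It sets out from 9 and comes back at 21.
- A Finkelstein exchange (NaI, acetone) would give the primary iodide F1, and zinc insertion (Zn dust, LiCl, THF) would give the alkylzinc iodide F2.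
- A Negishi coupling with commercial 2-bromo-1-iodo-3-methylbenzene (PdCl2(dppf), THF, rt), selective for the carbon–iodine bond, would give the ortho-bromoarene F3. The C4–C4a bond is then in place.
- Acidic methanolysis as in step 10 would free the tertiary bromoaryl alcohol F4.
- An intramolecular Buchwald–Hartwig etherification (Pd(OAc)2, 2,2'-bis(di-p-tolylphosphino)-1,1'-binaphthyl, K2CO3, toluene, 100 °C) is established for tertiary 4-(2-bromoaryl)butan-2-ols. It would close O1–C8a with the C2–O bond intact and give the 6-unsubstituted chroman F5.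
- Sterically governed C–H borylation ([Ir(OMe)(cod)]2, 4,4'-di-tert-butyl-2,2'-bipyridine, bis(pinacolato)diboron, THF, 60 °C) should pick C6–H, the only ring position without an ortho substituent, and give the 6-boronate F6.
- NaBO3 in THF–H2O would give the free chroman-6-ol F7, and Ac2O with pyridine would lead to 21.

Step 13. At the temperature needed for CO loss the tertiary alkyl–oxygen bond may ionise or eliminate. Intermolecular alkyne insertion may lead to oligomerisation, or the vinylcarbene intermediate may be diverted before CO insertion.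
- The fallback abandons the carbene branch at an earlier and more plentiful stage. It sets out from 6 and comes back at 21.
- Appel-type iodination (iodine, PPh3, imidazole, CH2Cl2) would give the epoxy iodide F8.
- Zinc-induced reductive ring opening (Zn dust, EtOH, reflux) would give the (R)-vinyl carbinol F9, with the tertiary C–O bond kept.
- 9-Borabicyclo[3.3.1]nonane should hydroborate only the monosubstituted alkene and give the B-alkyl borane F10.
- A B-alkyl Suzuki–Miyaura coupling with 2-bromo-1-iodo-3-methylbenzene (PdCl2(dppf), aq K3PO4, THF–DMF, rt) would reach the bromoaryl alcohol F4 without any protection of the tertiary hydroxyl.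
- From F4, the etherification, the borylation–oxidation and the acetylation described for step 12 lead to 21.

Step 9. The triethylsilyl group may be lost in the strongly basic medium, followed by 4-exo-tet closure of the alkoxide onto the tosylate, or E2 elimination may compete with substitution.
- The fallback makes that ring closure deliberate. It sets out from 8 and comes back at 11, skipping steps 8–10.
- A Williamson closure (KOt-Bu, THF, 0 °C to rt) would give the 2,2-disubstituted oxetane F11.
- Monolithium acetylide F12 (acetylene, n-BuLi, THF, −78 °C) in the presence of BF3·OEt2 at −78 °C should open the Lewis-acid-activated oxetane at its unsubstituted CH2 in an SN2 sense and give 11 directly with the tertiary C–O bond intact.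

**Further compounds**
F1 | step 12 | (3R,6E,10E)-1-iodo-3,7,11-trimethyl-3-(triethylsilyloxy)-12-(triisopropylsilyloxy)dodeca-6,10-diene | C/C(=C\CC/C(C)=C/CC[C@@](C)(O[Si](CC)(CC)CC)CCI)CO[Si](C(C)C)(C(C)C)C(C)C
F2 | step 12 | alkylzinc iodide derived from F1, (3R) | C/C(=C\CC/C(C)=C/CC[C@@](C)(O[Si](CC)(CC)CC)CC[Zn]I)CO[Si](C(C)C)(C(C)C)C(C)C
F3 | step 12 | (3R,6E,10E)-1-(2-bromo-3-methylphenyl)-3,7,11-trimethyl-3-(triethylsilyloxy)-12-(triisopropylsilyloxy)dodeca-6,10-diene | C/C(=C\CC/C(C)=C/CC[C@@](C)(O[Si](CC)(CC)CC)CCc1cccc(C)c1Br)CO[Si](C(C)C)(C(C)C)C(C)C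
F4 | step 12 | (3R,6E,10E)-1-(2-bromo-3-methylphenyl)-3,7,11-trimethyl-12-(triisopropylsilyloxy)dodeca-6,10-dien-3-ol | C/C(=C\CC/C(C)=C/CC[C@@](C)(O)CCc1cccc(C)c1Br)CO[Si](C(C)C)(C(C)C)C(C)C
F5 | step 12 | (R)-2,8-dimethyl-2-[(3E,7E)-4,8-dimethyl-9-(triisopropylsilyloxy)nona-3,7-dienyl]chroman | C/C(=C\CC[C@]1(C)CCc2cccc(C)c2O1)CC/C=C(\C)CO[Si](C(C)C)(C(C)C)C(C)C
F6 | step 12 | 6-(4,4,5,5-tetramethyl-1,3,2-dioxaborolan-2-yl) derivative of F5, (R) | C/C(=C\CC[C@]1(C)CCc2cc(B3OC(C)(C)C(C)(C)O3)cc(C)c2O1)CC/C=C(\C)CO[Si](C(C)C)(C(C)C)C(C)C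
F7 | step 12 | (R)-2,8-dimethyl-2-[(3E,7E)-4,8-dimethyl-9-(triisopropylsilyloxy)nona-3,7-dienyl]chroman-6-ol | C/C(=C\CC[C@]1(C)CCc2cc(O)cc(C)c2O1)CC/C=C(\C)CO[Si](C(C)C)(C(C)C)C(C)C
F8 | step 13 | (2S,3R,6E,10E)-2,3-epoxy-1-iodo-3,7,11-trimethyl-12-(triisopropylsilyloxy)dodeca-6,10-diene (same spatial arrangement as 6) | C/C(=C\CC/C(C)=C/CC[C@@]1(C)O[C@@H]1CI)CO[Si](C(C)C)(C(C)C)C(C)C
F9 | step 13 | (3R,6E,10E)-3,7,11-trimethyl-12-(triisopropylsilyloxy)dodeca-1,6,10-trien-3-ol | C/C(=C\CC/C(C)=C/CC[C@@](C)(O)C=C)CO[Si](C(C)C)(C(C)C)C(C)C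
F10 | step 13 | (3S,6E,10E)-1-(9-borabicyclo[3.3.1]nonan-9-yl)-3,7,11-trimethyl-12-(triisopropylsilyloxy)dodeca-6,10-dien-3-ol (descriptor changes by priority only) | C/C(=C\CC/C(C)=C/CC[C@@](C)(O)CCB1C2CCCC1CCC2)CO[Si](C(C)C)(C(C)C)C(C)C
F11 | step 9 | (R)-2-methyl-2-[(3E,7E)-4,8-dimethyl-9-(triisopropylsilyloxy)nona-3,7-dienyl]oxetane | C/C(=C\CC/C(C)=C/CC[C@]1(C)CCO1)CO[Si](C(C)C)(C(C)C)C(C)C
F12 | step 9 | monolithium acetylide | [Li]C#C
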